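A rise in free catalyst from 0.200 mM to 0.300 mM carried the product at 31 min from 67.1 mM to 82.2 mM, and I began by asking which given number mattered that much.

| setting | north-east | west | south-west | east |
|---|---|---|---|---|
| substrate | 100 mM | 100 mM | 150 mM | 100 mM |
| partner | 200 mM | 200 mM | 200 mM | 400 mM |
| free catalyst | 0.200 mM | 0.300 mM | 0.200 mM | 0.400 mM |
| time |  |  |  | 31 min |

| run | time / min | [product] / mM |
|---|---|---|
| north-east run | 3.9 | 24.4 |
| north-east run | 7.8 | 40.1 |
| north-east run | 12 | 50.8 |
| north-east run | 16 | 57.5 |
| north-east run | 19 | 61.1 |
| north-east run | 23 | 64.1 |
| north-east run | 27 | 65.9 |
| north-east run | 31 | 67.1 |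
| west run | 3.9 | 37.0 |
| west run | 7.8 | 56.6 |
| west run | 12 | 68.3 |
| west run | 16 | 74.5 |
| west run | 19 | 77.4 |
| west run | 23 | 80.2 |
| west run | 27 | 80.8 |
| west run | 31 | 82.2 |
| south-west run | 3.9 | 35.2 |
| south-west run | 7.8 | 58.8 |
| south-west run | 12 | 73.1 |
| south-west run | 16 | 81.5 |
| south-west run | 19 | 84.8 |
| south-west run | 23 | 87.8 |
| south-west run | 27 | 89.7 |
| south-west run | 31 | 91.5 |

(standard deviation of a reading: 0.3 mM)

1. reaction order in [free catalyst] at the outset, round the charge of the north-east run, defined at two percent of the substrate turned into product
2. reaction order in [substrate] at the outset, round the charge of the north-east run, defined at two percent of the substrate turned into product (one fixed amount of product, the same in the runs compared)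
3. product in the east run at 31 min, as a share of the substrate charged

- Overall: substrate + partner -> product, with free catalyst as catalyst.
- Constant volume, constant temperature.
- The analysis sees a species whether free or bound.
- An order is taken over about fifteen percent of the charge, up and down.

I went through the charges in turn. Substrate mattered little for the early share turned: at 3.9 min the north-east run had turned 24.4% and the south-west run, with 150 mM, 23.5%, so I took its order as 1. The exact time mattered little late in the north-east run, which gained 1.20 mM over its last 4.00 min. Partner was never varied in these runs, so its doubling in the east run stayed unmeasured. Free catalyst had to be known well.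

I measured progress at the first reading as the logarithm of (substrate charge × (partner charge − product)) over (partner charge × (substrate charge − product)):

north-east: 0.150; west: 0.257; ratio: 1.72

A ratio above 1.50 can mean an order above one, or a fixed amount of each charge doing no work, and two charges cannot separate these. I reckoned the second:

dead slice = (ratio × north-east charge − west charge) / (ratio − one) = 0.0613 mM

This dead slice, the fixed amount of each charge that I took to do no work, read here from two first readings, leaves a working catalyst equal to charge minus slice. The order in free catalyst at the north-east charge is then charge over working catalyst, 1.44. The east run then holds 2.44 times the north-east working catalyst.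

The forecast gave 1.33, 1 and 98.5%, reading the ratio as an order: “This suggests a partly dimeric or cooperative active form.” My order differs from its figure.

The flask gave 1.4, 1.0 and 98.4%.

    free catalyst + partner ⇌ catalyst-reagent complex, settled at all times (12.90 M⁻¹)
    catalyst-reagent complex + substrate → product + free catalyst (738.0 M⁻¹ min⁻¹)
    partner → lost reagent (0.07500 min⁻¹)
    free catalyst + impurity → spent catalyst

The north-east run shows the reason: with the conversion of free catalyst and impurity into spent catalyst (catalyst poisoning) taken away, its apparent order in free catalyst falls from 1.4 to 1.0. My dead slice, as read, is 30.6% of the north-east charge against 15.3% of the east charge. Scaling the logarithm of substrate left in the east run by charge over working catalyst, 1.18, turns 98.4% into 99.2%, and the east flask without the impurity reaches 99.2%.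

The numbers in the tables are calculated with constants of no real substance; the scatter is artificial.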